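(Its constants are invented; the rest is arithmetic.)

In a one-step world the enzyme would meet the starting material and nothing else, and the rate of making target would follow the enzyme charge in plain proportion. This flask gives the enzyme a second customer.

starting material 0.10 M; second substrate 0.100 M; enzyme 10 µM

    starting material → uncatalysed product (k1 = 0.00472 h⁻¹)
    2 second substrate → homo dimer (k2 = 0.265 M⁻¹ h⁻¹)
    complex B → enzyme + second product (k3 = 448 h⁻¹)
    second substrate + enzyme ⇌ complex B (K4 = 240 M⁻¹, k4 = 3.30 × 10⁵ M⁻¹ h⁻¹)
    starting material + enzyme ⇌ complex A (K5 = 9.55 M⁻¹, k5 = 1.44 × 10⁶ M⁻¹ h⁻¹)
    complex A → enzyme + target (k6 = 538 h⁻¹)

- two of one species on the left: rate k times its square, two consumed each time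
- charge of starting material (flask): 0.10 M

- apparent order in second substrate when 30 % of the starting material are converted (percent change of the rate of making target for one percent more second substrate charged)
- apparent order in enzyme when 30 % of the starting material are converted (percent change of the rate of making target for one percent more enzyme charged)

On the fastest rung, a free enzyme takes up starting material at 1.44 × 10⁵ h⁻¹ and second substrate at 33000 h⁻¹. The complexes turn over at 538 h⁻¹ and 448 h⁻¹, so the forms of the enzyme keep a steady balance on a scale far shorter than the hours of the run. In that balance each substrate is weighed against its Michaelis constant, 0.105 M for starting material and 0.00552 M for second substrate, so complex B is the resting state while second substrate lasts.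

On the next rung, the enzyme at full speed uses 0.00448 M h⁻¹ of second substrate, so the charge lasts it 22.3 h. Dimer formation starts out faster than that. The uncatalysed route is the slowest rung, with a half-life of 147 h.

The moment asked about comes at 24.5 h, later than that clearing time. The yardstick there is the clear-enzyme rate, the rate of making target at this conversion with c(second substrate) at zero. With starting material at 0.666 of its Michaelis constant, it comes to 0.00215 M h⁻¹.

Letting the tail of second substrate decay from the clearing time gives 0.00325 M left, which holds back 26.1 % of the clear-enzyme rate. The residue depends exponentially on the time past clearing, and both the clearing time and the moment of this conversion move with the charge and the enzyme, so this reckoning gives no figure for the orders. It commits to their direction: a negative order in second substrate and an order above one in enzyme. It counts no dimer, so the residue is on the high side.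

The forecast gives −0.25 and 1.25, on the ground that “a small change in charge or enzyme shifts the residual inhibitor by more than its own percentage”.

The simulation gives −0.14 and 1.1. The rate at that moment is 0.00187 M h⁻¹, lower than the clear-enzyme rate by 13.0 %. The same yardstick serves later in the run. When 30 % of the starting material remains, it comes to 0.00119 M h⁻¹, which is 0.636 of the earlier rate, and at 45.9 h the simulated ratio is 0.64.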